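**Retrosynthetic overview**

1. Locants: ring A = C1–C5 + C10, ring B = C5–C10, C11 = side-chain carbon on C7; β = face of the C5 methyl. The target is read as 4β,5β-dimethyl, 7β-isopropenyl, 10α-H, 2α-OH, 8α-OH, 9α-acyloxy, with C4 = S.
2. Feature used: the vicinal O8/O9 pair of ring B is taken as a masked C8=C9 cyclohexene, a Diels–Alder retron in which the diene ends C7 and C10 and the alkene carbons C5 and C6 hold every ring B stereocentre. The late steps are therefore C2 ketone reduction, O9 acylation, dehydration at C11 and cis-dihydroxylation.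
3. Key disconnection: C5–C10 and C6–C7 by an intramolecular Diels–Alder reaction of an acyclic E,E-trienyl dithiane; rings B and A form together and no ring exists before that step.
4. The triene is cut at the dithiane carbon C2: C2–C3 leads to a chiral iodide from methyl (S)-3-hydroxy-2-methylpropanoate (source of C4), and C1–C2 to a dienyl bromide from 2-methylbut-3-yn-2-ol and methyl acrylate.

Key step: step 14

**Route**

Step 1
Reactants: 1 methyl (S)-3-hydroxy-2-methylpropanoate
Product: 2 methyl (2S)-3-[(tert-butyldimethylsilyl)oxy]-2-methylpropanoate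
Conditions: TBSCl, imidazole, CH2Cl2, 0 °C to rt
Reagents that add atoms: tert-butyldimethylsilyl chloride, CC(C)(C)[Si](C)(C)Cl
Why: Imidazole-promoted silylation protects the primary hydroxyl as its silyl ether and no bond to the stereocentre is touched.

Step 2
Reactants: 2 methyl (2S)-3-[(tert-butyldimethylsilyl)oxy]-2-methylpropanoate
Product: 3 (2S)-3-[(tert-butyldimethylsilyl)oxy]-N-methoxy-N,2-dimethylpropanamide
Conditions: MeNH(OMe)·HCl, i-PrMgCl, THF, −20 °C
Reagents that add atoms: N,O-dimethylhydroxylamine hydrochloride, CNOC.Cl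
Why: The chloromagnesium amide made in the flask acylates on the ester (Weinreb amide synthesis) at low temperature faster than it enolises it, so the α-stereocentre should be kept.

Step 3
Reactants: 3 (2S)-3-[(tert-butyldimethylsilyl)oxy]-N-methoxy-N,2-dimethylpropanamide
Product: 4 (3S)-4-[(tert-butyldimethylsilyl)oxy]-3-methylbutan-2-one
Conditions: MeMgBr, THF, 0 °C; aq. NH4Cl
Reagents that add atoms: methylmagnesium bromide, C[Mg]Br
Why: Weinreb ketone synthesis, in which the chelated tetrahedral magnesium adduct lasts until work-up, so one methyl adds and the ketone never meets the Grignard reagent.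

Step 4
Reactants: 4 (3S)-4-[(tert-butyldimethylsilyl)oxy]-3-methylbutan-2-one
Product: 5 tert-butyl{[(2R)-2,3-dimethylbut-3-en-1-yl]oxy}dimethylsilane
Conditions: Ph3PCH3Br, KOt-Bu, THF, 0 °C; then 4, −78 °C to 0 °C
Reagents that add atoms: methyltriphenylphosphonium bromide, C[P+](c1ccccc1)(c1ccccc1)c1ccccc1.[Br-]
Why: Wittig methylenation with the lithium-free ylide, which should add to the methyl ketone at low temperature faster than it enolises it, so the neighbouring stereocentre is carried through (S becomes R only by the change of priorities).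

Step 5
Reactants: 5 tert-butyl{[(2R)-2,3-dimethylbut-3-en-1-yl]oxy}dimethylsilane
Product: 6 (2R)-2,3-dimethylbut-3-en-1-ol
Conditions: Bu4NF, THF, 0 °C to rt
Reagents that add atoms: none
Why: Fluoride cleaves the Si–O bond (desilylation) and the volatile alcohol is carried on as a concentrated solution.

Step 6
Reactants: 6 (2R)-2,3-dimethylbut-3-en-1-ol
Product: 7 (3R)-4-iodo-2,3-dimethylbut-1-ene
Conditions: I2, PPh3, imidazole, CH2Cl2, 0 °C, dark
Reagents that add atoms: iodine, II
Why: Appel-type iodination, an SN2 displacement of the oxyphosphonium group at the primary carbon under buffered conditions that leaves the allylic stereocentre and the alkene alone.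

Step 7
Reactants: 8 2-methylbut-3-yn-2-ol
Product: 9 triethyl[(2-methylbut-3-yn-2-yl)oxy]silane
Conditions: TESCl, imidazole, DMAP (cat.), DMF, rt
Reagents that add atoms: chlorotriethylsilane, CC[Si](Cl)(CC)CC
Why: DMAP-catalysed silylation of the tertiary propargylic hydroxyl, which the slim alkyne leaves accessible.

Step 8
Reactants: 9 triethyl[(2-methylbut-3-yn-2-yl)oxy]silane
Product: 11 triethyl{[(3E)-4-iodo-2-methylbut-3-en-2-yl]oxy}silane, via alkenylzirconocene chloride 10 (not isolated)
Conditions: Cp2Zr(H)Cl, THF, rt; then I2, 0 °C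
Reagents that add atoms: iodine, II
Why: Hydrozirconation is a syn addition that places zirconium on the terminal carbon away from the quaternary centre, and iodinolysis of the C–Zr bond goes with retention, which sets the E alkene.

Step 9
Reactants: 11 triethyl{[(3E)-4-iodo-2-methylbut-3-en-2-yl]oxy}silane; 12 methyl acrylate
Product: 13 methyl (2E,4E)-6-methyl-6-[(triethylsilyl)oxy]hepta-2,4-dienoate
Conditions: Pd(OAc)2 (cat.), K2CO3, Bu4NCl, DMF, rt to 50 °C
Reagents that add atoms: none
Why: Heck reaction under ligand-free phase-transfer conditions, in which oxidative addition of zerovalent palladium (formed from Pd(OAc)2) into the C–I bond with retention, syn insertion of the acrylate and syn β-hydride elimination give the new E alkene.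

Step 10
Reactants: 13 methyl (2E,4E)-6-methyl-6-[(triethylsilyl)oxy]hepta-2,4-dienoate
Product: 14 (2E,4E)-6-methyl-6-[(triethylsilyl)oxy]hepta-2,4-dien-1-ol
Conditions: i-Bu2AlH, CH2Cl2, −78 °C; aq. potassium sodium tartrate
Reagents that add atoms: none
Why: 1,2-Reduction of the conjugated ester by the aluminium hydride at −78 °C gives the allylic alcohol without touching the diene or the silyl ether.

Step 11
Reactants: 14 (2E,4E)-6-methyl-6-[(triethylsilyl)oxy]hepta-2,4-dien-1-ol
Product: 15 {[(3E,5E)-7-bromo-2-methylhepta-3,5-dien-2-yl]oxy}triethylsilane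
Conditions: CBr4, PPh3, 2,6-lutidine, CH2Cl2, −30 °C
Reagents that add atoms: carbon tetrabromide, BrC(Br)(Br)Br
Why: Appel bromination by SN2 displacement at the primary dienylic carbon under lutidine buffering should keep the E,E geometry and the acid-labile tertiary silyl ether, and the bromide is used at once.

Step 12
Reactants: 16 1,3-dithiane; 7 (3R)-4-iodo-2,3-dimethylbut-1-ene
Product: 18 2-[(2S)-2,3-dimethylbut-3-en-1-yl]-1,3-dithiane, via 2-lithio-1,3-dithiane 17 (not isolated)
Conditions: n-BuLi, THF, −30 °C; then 7, −78 °C to 0 °C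
Reagents that add atoms: none
Why: Corey–Seebach alkylation, in which the soft unhindered dithiane anion displaces the primary iodide by SN2 at low temperature in preference to E2, and the stereocentre is not a reacting atom.

Step 13
Reactants: 18 2-[(2S)-2,3-dimethylbut-3-en-1-yl]-1,3-dithiane; 15 {[(3E,5E)-7-bromo-2-methylhepta-3,5-dien-2-yl]oxy}triethylsilane
Product: 20 triethyl({(3E,5E)-7-{2-[(2S)-2,3-dimethylbut-3-en-1-yl]-1,3-dithian-2-yl}-2-methylhepta-3,5-dien-2-yl}oxy)silane, via lithiated dithiane 19 (not isolated)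
Conditions: t-BuLi, THF/HMPA (10:1), −78 °C; then 15, −78 °C
Reagents that add atoms: none
Why: Second Corey–Seebach alkylation, in which the C2 anion attacks the primary α-carbon of the dienyl bromide by direct SN2 (the bulky silyloxy-substituted far terminus disfavours SN2′ and SN2″ attack) and the E,E geometry is untouched.

Step 14
Reactants: 20 triethyl({(3E,5E)-7-{2-[(2S)-2,3-dimethylbut-3-en-1-yl]-1,3-dithian-2-yl}-2-methylhepta-3,5-dien-2-yl}oxy)silane
Product: 21 trans-fused octal-8-ene with a spiro-1,3-dithiane at C2; 4β,5β-dimethyl; 7β-[2-(triethylsilyloxy)propan-2-yl]; 10α-H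
Conditions: toluene (0.01 M, degassed), BHT (cat.), base-washed sealed tube, 180 °C
Reagents that add atoms: none
Why: On heating, the C7=C8–C9=C10 diene and the C5=C6 alkene combine in a concerted, suprafacial [4+2] cycloaddition; the closest known reaction type is the thermal type 1 intramolecular Diels–Alder reaction of unactivated 1,7,9-decatrienes to trans-fused octalins. Ring B is closed by the cycloaddition itself through the new C5–C10 and C6–C7 bonds, and ring A is closed in the fused mode by the same C5–C10 bond, the C1–C4 tether folding as a chair between C5 and C10. C5 and C10 are set trans by the tether-exo transition state, in which the C5 methyl lies endo under the diene; C7 is set by the E,E geometry, because the two outside groups of the diene (C1 on C10 and the silyloxypropyl group on C7) must end cis to each other and to the endo methyl. The absolute sense comes from C4, whose methyl stays equatorial on the chair tether (axial, it would face the axial sulfur on C2), so the diene reaches only one face of the alkene and the 4,5-dimethyl groups end cis. The selectivity needed is trans over cis ring fusion together with this facial bias; the fully substituted alkene carbon C5 and the geminal thioacetal on C2, which holds the tether in the chair and speeds ring closure, are the substrate features relied on, while BHT, base-washed glass and dilution protect the diene and the tertiary allylic silyl ether.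

Step 15
Reactants: 21 trans-fused octal-8-ene with a spiro-1,3-dithiane at C2; 4β,5β-dimethyl; 7β-[2-(triethylsilyloxy)propan-2-yl]; 10α-H
Product: 22 4β,5β-dimethyl-7β-[2-(triethylsilyloxy)propan-2-yl]-10α-H-octal-8-en-2-one
Conditions: MeI, CaCO3, MeCN/H2O (4:1), 45 °C
Reagents that add atoms: water, O
Why: Alkylative dithiane hydrolysis, in which S-methylation makes a sulfonium leaving group and water captures the thionium ion under CaCO3 buffering that the ring alkene and the tertiary silyl ether tolerate, with no stereocentre α to the new ketone.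

Step 16
Reactants: 22 4β,5β-dimethyl-7β-[2-(triethylsilyloxy)propan-2-yl]-10α-H-octal-8-en-2-one
Product: 23 8α,9α-dihydroxy-4β,5β-dimethyl-7β-[2-(triethylsilyloxy)propan-2-yl]-10α-H-decalin-2-one
Conditions: OsO4 (cat.), NMO, acetone/H2O (4:1), rt
Reagents that add atoms: osmium tetroxide, O=[Os](=O)(=O)=O; N-methylmorpholine N-oxide, C[N+]1([O-])CCOCC1; water, O
Why: Catalytic osmylation adds both oxygens suprafacially to C8=C9 from the α face, away from the axial C5 methyl and the pseudoaxial C7 side chain, which sets the cis-8α,9α-diol.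

Step 17
Reactants: 23 8α,9α-dihydroxy-4β,5β-dimethyl-7β-[2-(triethylsilyloxy)propan-2-yl]-10α-H-decalin-2-one
Product: 24 8α,9α-O-isopropylidene-4β,5β-dimethyl-7β-[2-(triethylsilyloxy)propan-2-yl]-10α-H-decalin-2-one
Conditions: 2-methoxypropene, PPTS (cat.), CH2Cl2, 0 °C
Reagents that add atoms: 2-methoxypropene, COC(C)=C
Why: Acid-catalysed acetal formation on the cis-vicinal diol gives the five-membered acetonide, while the ketone and the tertiary silyl ether are inert to PPTS.

Step 18
Reactants: 24 8α,9α-O-isopropylidene-4β,5β-dimethyl-7β-[2-(triethylsilyloxy)propan-2-yl]-10α-H-decalin-2-one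
Product: 25 7β-(2-hydroxypropan-2-yl)-8α,9α-O-isopropylidene-4β,5β-dimethyl-10α-H-decalin-2-one
Conditions: HF·pyridine, pyridine, THF, 0 °C to rt
Reagents that add atoms: none
Why: Buffered hydrogen fluoride cleaves the tertiary Si–O bond (desilylation) under conditions that leave the acetonide and the ketone untouched.

Step 19
Reactants: 25 7β-(2-hydroxypropan-2-yl)-8α,9α-O-isopropylidene-4β,5β-dimethyl-10α-H-decalin-2-one
Product: 26 7β-isopropenyl-8α,9α-O-isopropylidene-4β,5β-dimethyl-10α-H-decalin-2-one
Conditions: methyl N-(triethylammoniosulfonyl)carbamate (Burgess reagent), toluene, rt to 50 °C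
Reagents that add atoms: none
Why: Burgess dehydration, an intramolecular syn elimination of the tertiary sulfamate in which a syn-periplanar methyl hydrogen is always at hand whereas reaching H7 would force the two C11 methyls to eclipse C6 and C8, so the isopropenyl alkene should form and C7 stays as set.

Step 20
Reactants: 26 7β-isopropenyl-8α,9α-O-isopropylidene-4β,5β-dimethyl-10α-H-decalin-2-one
Product: 27 8α,9α-dihydroxy-7β-isopropenyl-4β,5β-dimethyl-10α-H-decalin-2-one
Conditions: AcOH/H2O (4:1), 45 °C
Reagents that add atoms: none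
Why: Acid-catalysed acetal hydrolysis in aqueous acetic acid, a weak acid that the isopropenyl group and the ketone should withstand.

Step 21
Reactants: 27 8α,9α-dihydroxy-7β-isopropenyl-4β,5β-dimethyl-10α-H-decalin-2-one; 28 (Z)-3-methylpent-2-enoic acid
Product: 30 8α-hydroxy-7β-isopropenyl-4β,5β-dimethyl-9α-[(Z)-3-methylpent-2-enoyloxy]-10α-H-decalin-2-one, via Yamaguchi mixed anhydride 29 (not isolated)
Conditions: 28, 2,4,6-trichlorobenzoyl chloride, Et3N, toluene, rt; then 27, DMAP, 0 °C to rt
Reagents that add atoms: none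
Why: Yamaguchi esterification, in which DMAP opens the mixed anhydride at the enoyl carbonyl and the acylpyridinium should acylate the equatorial C9 hydroxyl in preference to the axial C8 hydroxyl, which is flanked by the C7 isopropenyl group and syn-axial hydrogens, while mild base and low temperature are meant to keep the Z geometry.

Step 22
Reactants: 30 8α-hydroxy-7β-isopropenyl-4β,5β-dimethyl-9α-[(Z)-3-methylpent-2-enoyloxy]-10α-H-decalin-2-one
Product: 31 CNP0129603.1: 2α,8α-dihydroxy-7β-isopropenyl-4β,5β-dimethyl-9α-[(Z)-3-methylpent-2-enoyloxy]-10α-H-decalin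
Conditions: LiBH(s-Bu)3 (2.2 equiv), THF, −78 °C; AcOH quench at −78 °C
Reagents that add atoms: none
Why: The bulky trialkylborohydride attacks the C2 ketone along the equatorial trajectory (the axial path on the α face is blocked by the axial hydrogens on C4 and C10), which sets the axial 2α-alcohol, and at −78 °C the β,β-disubstituted enoate ester should not be reduced.

**Compound list**

1 | methyl (S)-3-hydroxy-2-methylpropanoate | COC(=O)[C@@H](C)CO | starting material
2 | methyl (2S)-3-[(tert-butyldimethylsilyl)oxy]-2-methylpropanoate | COC(=O)[C@@H](C)CO[Si](C)(C)C(C)(C)C | intermediate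
3 | (2S)-3-[(tert-butyldimethylsilyl)oxy]-N-methoxy-N,2-dimethylpropanamide | CON(C)C(=O)[C@@H](C)CO[Si](C)(C)C(C)(C)C | intermediate
4 | (3S)-4-[(tert-butyldimethylsilyl)oxy]-3-methylbutan-2-one | CC(=O)[C@@H](C)CO[Si](C)(C)C(C)(C)C | intermediate
5 | tert-butyl{[(2R)-2,3-dimethylbut-3-en-1-yl]oxy}dimethylsilane | C=C(C)[C@@H](C)CO[Si](C)(C)C(C)(C)C | intermediate
6 | (2R)-2,3-dimethylbut-3-en-1-ol | C=C(C)[C@@H](C)CO | intermediate
7 | (3R)-4-iodo-2,3-dimethylbut-1-ene | C=C(C)[C@@H](C)CI | intermediate
8 | 2-methylbut-3-yn-2-ol | CC(C)(O)C#C | starting material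
9 | triethyl[(2-methylbut-3-yn-2-yl)oxy]silane | CC(C)(O[Si](CC)(CC)CC)C#C | intermediate
10 | (E)-alkenylzirconocene chloride from 9 (not isolated) | CC(C)(O[Si](CC)(CC)CC)/C=C/[Zr](Cl)(C1C=CC=C1)C1C=CC=C1 | intermediate
11 | triethyl{[(3E)-4-iodo-2-methylbut-3-en-2-yl]oxy}silane | CC(C)(O[Si](CC)(CC)CC)/C=C/I | intermediate
12 | methyl acrylate | COC(=O)C=C | starting material
13 | methyl (2E,4E)-6-methyl-6-[(triethylsilyl)oxy]hepta-2,4-dienoate | COC(=O)/C=C/C=C/C(C)(C)O[Si](CC)(CC)CC | intermediate
14 | (2E,4E)-6-methyl-6-[(triethylsilyl)oxy]hepta-2,4-dien-1-ol | OC/C=C/C=C/C(C)(C)O[Si](CC)(CC)CC | intermediate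
15 | {[(3E,5E)-7-bromo-2-methylhepta-3,5-dien-2-yl]oxy}triethylsilane | BrC/C=C/C=C/C(C)(C)O[Si](CC)(CC)CC | intermediate
16 | 1,3-dithiane | C1CSCSC1 | starting material
17 | 2-lithio-1,3-dithiane (not isolated) | [Li]C1SCCCS1 | intermediate
18 | 2-[(2S)-2,3-dimethylbut-3-en-1-yl]-1,3-dithiane | C=C(C)[C@@H](C)CC1SCCCS1 | intermediate
19 | 2-lithio derivative of 18 (not isolated) | C=C(C)[C@@H](C)CC1([Li])SCCCS1 | intermediate
20 | triethyl({(3E,5E)-7-{2-[(2S)-2,3-dimethylbut-3-en-1-yl]-1,3-dithian-2-yl}-2-methylhepta-3,5-dien-2-yl}oxy)silane | C=C(C)[C@@H](C)CC1(SCCCS1)C/C=C/C=C/C(C)(C)O[Si](CC)(CC)CC | intermediate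
21 | trans-fused octal-8-ene with a spiro-1,3-dithiane at C2; 4β,5β-dimethyl; 7β-[2-(triethylsilyloxy)propan-2-yl]; 10α-H | CC(C)(O[Si](CC)(CC)CC)[C@H]1C[C@]2(C)[C@@H](C)CC3(SCCCS3)C[C@H]2C=C1 | intermediate
22 | 4β,5β-dimethyl-7β-[2-(triethylsilyloxy)propan-2-yl]-10α-H-octal-8-en-2-one | CC(C)(O[Si](CC)(CC)CC)[C@H]1C[C@]2(C)[C@@H](C)CC(=O)C[C@H]2C=C1 | intermediate
23 | 8α,9α-dihydroxy-4β,5β-dimethyl-7β-[2-(triethylsilyloxy)propan-2-yl]-10α-H-decalin-2-one | CC(C)(O[Si](CC)(CC)CC)[C@H]1C[C@]2(C)[C@@H](C)CC(=O)C[C@H]2[C@H](O)[C@@H]1O | intermediate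
24 | 8α,9α-O-isopropylidene-4β,5β-dimethyl-7β-[2-(triethylsilyloxy)propan-2-yl]-10α-H-decalin-2-one | CC(C)(O[Si](CC)(CC)CC)[C@H]1C[C@]2(C)[C@@H](C)CC(=O)C[C@H]2[C@H](OC3(C)C)[C@@H]1O3 | intermediate
25 | 7β-(2-hydroxypropan-2-yl)-8α,9α-O-isopropylidene-4β,5β-dimethyl-10α-H-decalin-2-one | CC(C)(O)[C@H]1C[C@]2(C)[C@@H](C)CC(=O)C[C@H]2[C@H](OC3(C)C)[C@@H]1O3 | intermediate
26 | 7β-isopropenyl-8α,9α-O-isopropylidene-4β,5β-dimethyl-10α-H-decalin-2-one | C=C(C)[C@H]1C[C@]2(C)[C@@H](C)CC(=O)C[C@H]2[C@H](OC3(C)C)[C@@H]1O3 | intermediate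
27 | 8α,9α-dihydroxy-7β-isopropenyl-4β,5β-dimethyl-10α-H-decalin-2-one | C=C(C)[C@H]1C[C@]2(C)[C@@H](C)CC(=O)C[C@H]2[C@H](O)[C@@H]1O | intermediate
28 | (Z)-3-methylpent-2-enoic acid | OC(=O)/C=C(/C)CC | starting material
29 | (Z)-3-methylpent-2-enoic 2,4,6-trichlorobenzoic anhydride (not isolated) | O=C(OC(=O)/C=C(/C)CC)c1c(Cl)cc(Cl)cc1Cl | intermediate
30 | 8α-hydroxy-7β-isopropenyl-4β,5β-dimethyl-9α-[(Z)-3-methylpent-2-enoyloxy]-10α-H-decalin-2-one | C=C(C)[C@H]1C[C@]2(C)[C@@H](C)CC(=O)C[C@H]2[C@H](OC(=O)/C=C(/C)CC)[C@@H]1O | intermediate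
31 | CNP0129603.1: 2α,8α-dihydroxy-7β-isopropenyl-4β,5β-dimethyl-9α-[(Z)-3-methylpent-2-enoyloxy]-10α-H-decalin | C=C(C)[C@H]1C[C@]2(C)[C@@H](C)C[C@H](O)C[C@H]2[C@H](OC(=O)/C=C(/C)CC)[C@@H]1O | target

**Step count**

Total: 22 steps. Longest linear sequence: 17 steps (steps 1–6 and 12–22).

**Steps most likely to fail**

Step 14. What may go wrong: the cis-fused and the C4-mismatched transition states may compete with the trans pathway, and material may be lost through the C–S bonds or the allylic silyl ether during the long heating. The fallback sets out from 20 and comes back at 22; it changes the cyclisation substrate and the order of unmasking. Triene 20 is hydrolysed with MeI and CaCO3 in aqueous MeCN to the trienone (3S,7E,9E)-2,3,11-trimethyl-11-[(triethylsilyl)oxy]dodeca-1,7,9-trien-5-one F1. F1 is ketalised under aprotic conditions (1,2-bis(trimethylsilyloxy)ethane, catalytic TMSOTf, CH2Cl2, −78 °C) to the 1,3-dioxolane triene F2. The oxygen ketal keeps the geminal substitution and an axial heteroatom on C2, so the chair-tether control of the C4 relay is retained, but it has no C–S bond to break. F2 is cyclised in toluene with BHT at 180 °C or above to the dioxolane cycloadduct F3, and PPTS in wet acetone then releases ketone 22, so step 15 is no longer needed.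

Step 19. What may go wrong: ionisation of the tertiary sulfamate (E1 in place of the syn elimination) would lead to loss of H7, giving the tetrasubstituted C7=C11 alkene and erasing the C7 stereocentre. The fallback sets out from 23 and comes back at 27; it replaces the syn elimination on the acetonide by a base-induced anti elimination on a differently protected substrate. HF·pyridine frees the tertiary alcohol of 23 to give the keto triol F4. Excess SOCl2 in pyridine/CH2Cl2 at −30 °C ties the cis-8α,9α-diol as its cyclic sulfite and turns the tertiary hydroxyl into a chlorosulfite, which pyridine eliminates through the exposed methyl hydrogens (E2) to the isopropenyl cyclic sulfite F5. Aqueous NaOH in THF at 0 °C hydrolyses the sulfite to diol 27, which also replaces steps 17, 18 and 20.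

Step 21. What may go wrong: acyl transfer to O8 or to both hydroxyls, and Z to E or α,β to β,γ isomerisation of the activated enoyl unit by the amine bases. The fallback sets out from 27 and 28 and comes back at 30; it is a tin-directed acylation without amine base. Diol 27 and Bu2SnO in refluxing toluene with removal of water give the dibutylstannylene acetal F6. Acid 28 is converted under neutral conditions with 1-chloro-N,N,2-trimethylprop-1-en-1-amine in CH2Cl2 at 0 °C into (Z)-3-methylpent-2-enoyl chloride F7. F6 and F7 in toluene at 0 °C should acylate the equatorial O9, the oxygen that stannylene acetals of cis-diols on six-membered rings activate, and aqueous work-up gives 30.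

**Further compounds**

F1 | step 14 | (3S,7E,9E)-2,3,11-trimethyl-11-[(triethylsilyl)oxy]dodeca-1,7,9-trien-5-one | C=C(C)[C@@H](C)CC(=O)C/C=C/C=C/C(C)(C)O[Si](CC)(CC)CC
F2 | step 14 | triethyl({(3E,5E)-7-{2-[(2S)-2,3-dimethylbut-3-en-1-yl]-1,3-dioxolan-2-yl}-2-methylhepta-3,5-dien-2-yl}oxy)silane | C=C(C)[C@@H](C)CC1(OCCO1)C/C=C/C=C/C(C)(C)O[Si](CC)(CC)CC
F3 | step 14 | C2 ethylene ketal of 22 (trans-fused octal-8-ene; 4β,5β-dimethyl; 7β-[2-(triethylsilyloxy)propan-2-yl]; 10α-H) | CC(C)(O[Si](CC)(CC)CC)[C@H]1C[C@]2(C)[C@@H](C)CC3(OCCO3)C[C@H]2C=C1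
F4 | step 19 | 8α,9α-dihydroxy-7β-(2-hydroxypropan-2-yl)-4β,5β-dimethyl-10α-H-decalin-2-one | CC(C)(O)[C@H]1C[C@]2(C)[C@@H](C)CC(=O)C[C@H]2[C@H](O)[C@@H]1O
F5 | step 19 | 8α,9α-cyclic sulfite of 27 (either configuration at sulfur) | C=C(C)[C@H]1C[C@]2(C)[C@@H](C)CC(=O)C[C@H]2[C@H](OS3=O)[C@@H]1O3
F6 | step 21 | 8α,9α-O-dibutylstannylene acetal of 27 | C=C(C)[C@H]1C[C@]2(C)[C@@H](C)CC(=O)C[C@H]2[C@H](O[Sn]3(CCCC)CCCC)[C@@H]1O3
F7 | step 21 | (Z)-3-methylpent-2-enoyl chloride | ClC(=O)/C=C(/C)CC
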